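## Structural features

The target is a nine-membered carbocycle, numbered C1 (CH bearing the side chain), C2, C3, C4 (C–CH3), C5, C6, C7, C8 (C–CHO, formyl carbon C11) and C9 (CH–CHO, formyl carbon C10). The ring holds an E trisubstituted olefin C4=C5 and a second olefin C7=C8 whose ring bonds are cis and which is conjugated to the C11 formyl group. C1 carries the chain Cb(H)(CaH2OAc)(CcH2–CH2–CH=CMe2). The three stereocentres are contiguous: Cb (R), C1 (S) and C9 (S), with the C1 side chain and the C9 formyl group trans on the ring. C9–H is alpha to one aldehyde and gamma to the enal, so it epimerises easily and C7=C8 can slide into conjugation; the 2-ene-1,4-dial also closes readily to lactols, and the primary acetate forbids hydride or strong base at the end. The real difficulty is the medium ring itself: nine atoms, an E olefin inside it, closed next to two stereocentres. The key step uses the fact that C10 is a latent carboxyl and C1–Cb–Cc a latent allyl unit (Cc is a plain CH2 in the target). Tying the C10 oxygen to Cc gives a relaxed 13-membered allylic lactone (C10, C9, C8 … C2, C1, Cb, Cc, O), whose ester enolate can make the strained C1–C9 bond by a [3,3] shift.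

## Logic of the disconnections

**30 to 29.** The two formyl C=O groups are taken back to CH2OH. The enolisable ene-dial is the most fragile array and must come last. The forward step must oxidise both hydroxyls in one operation, so that no hydroxy-aldehyde survives long enough to close to a lactol, and must spare the acetate and C9.

**29 to 28 to 27.** The two O–Si bonds and the acetate C–O bond are cut. This places acetylation at a stage where Ca–OH is the only free hydroxyl. The silyl ethers must then come off without acyl migration, which calls for acidic fluoride.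

**27 to 26.** The Cb–H and Cc–H bonds are cut, leaving a Cb=Cc olefin with a free allylic hydroxyl on Ca. This removes the Cb stereocentre and returns exactly the olefin that the sigmatropic step leaves behind. The forward hydrogenation must choose the face by catalyst control and must touch only one of four trisubstituted olefins, so no other hydroxyl may be free.

**26 to 25 to 24 to 23.** The PMB ether on Ca, the silyl ether on C10–O and the C10 carboxyl are restored. The carboxyl is the natural product of an ester-enolate rearrangement. Reduction and silylation must precede PMB removal so that the C10 hydroxyl, homoallylic to C7=C8, cannot direct the hydrogenation.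

**23 to 20.** The C1–C9 bond is cut and the Cc–O bond re-formed. The nine-membered ring, its C1 and C9 stereocentres and the Cb=Cc olefin all collapse into a 13-membered lactone with one stereocentre (Cc) and three olefins made acyclically. The forward step needs alpha-enolisation of a beta,gamma-unsaturated lactone without conjugation, a defined ketene acetal geometry and a defined six-centre array.

**20 to 19.** The lactone C10–O bond is cut. The seco acid is open-chain and all its olefin geometries can be set one at a time. The forward closure must acylate a hindered secondary allylic alcohol without moving C7=C8 into conjugation.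

**19 to 17 to 15 to 14.** The tert-butyl ester is restored, the terminal CMe2 unit is removed (17 to 15 plus 16) and the Cc–CH2 bond is cut (15 to 14). Cc becomes a formyl carbon, so the only stereocentre of 20 comes from a reagent-controlled allylation of an enal. The allyl-to-prenyl exchange must leave the trisubstituted olefins alone.

**14 to 13 plus 10.** The C1=Cb double bond is cut. The whole Ca/Cb/Cc unit arrives as a 2-substituted acrolein, and the chain needs only a terminal vinyl group. The cross-metathesis must give the isomer with C2 trans to the formyl group.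

**13 to 11 plus 7.** The C5–C6 bond and the C4–CH3 bond are cut. A C6 alkyne and a five-carbon allylic chloride are joined in one flask. Methylalumination must be syn and regioselective, and the allylation must occur at the primary terminus with both olefin geometries kept.

**7 to 6 to 3 plus 4, 3 to 2 to 1.** The C–Cl bond, the C8–C9 bond and the C8–I bond are cut back to a symmetric butynediol. The C7=C8 geometry (C6 cis to C9) is fixed by a trans-hydroalumination rather than by an olefination. The coupling must retain that geometry and must not lactonise, hence the tert-butyl ester.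

**10 to 9 to 8.** The aldehyde is taken back to a symmetric diol. A monoetherification and an allylic oxidation are all that is required.

## Other disconnections considered

**Alternative 1:** The cut is C1–Cb, with a temporary O–Ca bond. The enal A1 would act as oxadiene (C10, C9, C1) toward the (Z)-enol ether A2 (Ca, Cb) under the chromium chloride complex of the adamantyl-salicylaldehyde/aminoindanol Schiff base (trivalent chromium), giving the all-cis dihydropyran A3.
- In its favour: Cb and C1, the adjacent pair, would be set together from achiral partners in one catalytic endo cycloaddition. On this point it is better than the chosen plan, which sets them in two events, one of them a hydrogenation under double stereodifferentiation (step 17). A3 also holds Ca at the aldehyde level and C10/C9 as an enol ether, a usable handle for C9.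
- Against it: the cycloaddition makes no bond of the carbocycle. The nine-membered ring, the E olefin (from the silyl alkyne), the C8–C9 bond and the C9 centre would all remain, and the ring would have to be closed end to end, the very operation the chosen plan avoids.
- Comparison: mechanistically a concerted [4+2] against a [3,3]; in step count it is probably no shorter once ring closure is included.

**Alternative 2:** The cut is made by adding a C4–C9 bond: the cis-hydrindanol monotosylate A4, as its potassium alkoxide, would fragment to the (E)-cyclononenone A5.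
- In its favour: the olefin geometry follows from the anti-periplanar arrangement in a rigid bicycle, and ring formation by fragmentation carries no closure penalty. In certainty of forming the ring and the E olefin it is the equal of the chosen plan, perhaps its better. C1 and Cb are already in place.
- Against it: A5 lacks C7=C8 and both formyl carbons. The C9 ketone would need a one-carbon homologation with control of C9, and C8 would need formylation and unsaturation in competition with the C1 alpha position, which is also epimerisable. A4 needs four ring stereocentres, three of which are destroyed.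
- Comparison: structure and olefin control are good, but functional-group economy and step count after the key step are clearly worse.

**Alternative 3:** The cut is C2–C3, with C5–C9 as the bond to be broken: the potassium alkoxide of the trans-dialkenylcyclopentenol A6 would undergo an anionic oxy-Cope shift to the nine-membered dienone A7.
- In its favour: like the chosen plan it builds the ring by a sigmatropic shift rather than by cyclisation, and in that respect is its equal. Its precursor is a five-membered ring, which is easier to make than a 13-membered lactone, so no macrolactonisation is needed; this is a point on which it is better. The E olefin should come from the chair array of a trans-dialkenyl system, and C7=C8 with its oxygenated carbon is already present.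
- Against it: C9 arrives as a hindered cross-conjugated ketone that still needs C10 and its stereocentre. C1 would be set only by protonation of the enolate, with no control element but Cb. The alkenyl-metal addition that makes A6 must be trans-selective.
- Comparison: the route to the precursor is shorter, but the route from the product is longer and stereochemically weaker than the chosen plan, where C10 and both ring stereocentres emerge in the key step.

Key step: step 13

Remark on the fixed structures: lactone 20 and acid 23 were checked atom by atom against the target and for the sense of the suprafacial shift. (R)-Cc with the E Cb=C1 olefin leads to the required C1; the ring-cis ketene acetal in a boat array leads to the required C9. They are consistent and are used unchanged.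

Assumption: the target's C9 configuration (formyl trans to the C1 chain) is taken to be the more stable one at this enolisable centre. Hex-1-en-5-yne is treated as a purchasable material.

## Route

Step 1
Reactants: 1 but-2-yne-1,4-diol
Product: 2 4-[(tert-butyldimethylsilyl)oxy]but-2-yn-1-ol
Conditions: TBSCl (0.35 equiv), imidazole, THF, 0 °C, diol in excess
Reagents that add atoms: tert-butyldimethylsilyl chloride, CC(C)(C)[Si](C)(C)Cl
Why: Statistical monosilylation of a cheap symmetric diol; excess diol suppresses the bis-ether and is washed out with water.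

Step 2
Reactants: 2 4-[(tert-butyldimethylsilyl)oxy]but-2-yn-1-ol
Product: 3 (Z)-4-[(tert-butyldimethylsilyl)oxy]-3-iodobut-2-en-1-ol
Conditions: NaAlH2(OCH2CH2OCH3)2, THF, 0 °C; then I2, −78 °C to 0 °C
Reagents that add atoms: iodine, II
Why: Hydroxyl-directed trans-hydroalumination places aluminium on the alkyne carbon distal to the free hydroxyl, and iodinolysis with retention gives the iodide with I cis to CH2OH; this fixes the later C7=C8 geometry (C6 cis to C9). The temperature is kept low so the alkenylalanate does not eliminate the silyloxy group.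

Step 3
Reactants: 3 (Z)-4-[(tert-butyldimethylsilyl)oxy]-3-iodobut-2-en-1-ol; 4 tert-butyl bromoacetate
Product: 6 tert-butyl (E)-3-{[(tert-butyldimethylsilyl)oxy]methyl}-5-hydroxypent-3-enoate, via Reformatsky reagent 5 (not isolated)
Conditions: Zn (Me3SiCl-activated), THF, rt (4 to 5, 3 equiv); then 3, Pd2(dba)3 (cat.), XPhos, THF, 50 °C
Reagents that add atoms: none
Why: Palladium-catalysed cross-coupling of an alkenyl iodide with a Reformatsky reagent (Negishi type) proceeds with retention of olefin geometry and forms C8–C9. One equivalent of 5 is spent on the hydroxyl, and the tert-butyl ester resists the zinc alkoxide, so no six-membered lactone forms.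

Step 4
Reactants: 6 tert-butyl (E)-3-{[(tert-butyldimethylsilyl)oxy]methyl}-5-hydroxypent-3-enoate
Product: 7 tert-butyl (E)-3-{[(tert-butyldimethylsilyl)oxy]methyl}-5-chloropent-3-enoate
Conditions: MsCl, 2,4,6-collidine, LiCl, DMF, 0 °C
Reagents that add atoms: lithium chloride, [Li+].[Cl-]
Why: Mesylation and in situ SN2 displacement by chloride at the primary allylic carbon; the other allyl terminus is fully substituted, so no transposition is expected.

Step 5
Reactants: 8 2-methylidenepropane-1,3-diol
Product: 9 2-{[(4-methoxybenzyl)oxy]methyl}prop-2-en-1-ol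
Conditions: NaH (1 equiv), THF/DMF, 0 °C; PMBCl (0.9 equiv), Bu4NI (cat.)
Reagents that add atoms: 4-methoxybenzyl chloride, COc1ccc(CCl)cc1
Why: Williamson monoetherification of a symmetric diol through its mono-alkoxide.

Step 6
Reactants: 9 2-{[(4-methoxybenzyl)oxy]methyl}prop-2-en-1-ol
Product: 10 2-{[(4-methoxybenzyl)oxy]methyl}prop-2-enal
Conditions: MnO2, CH2Cl2, rt; used at once
Reagents that add atoms: none
Why: Chemoselective oxidation of an allylic alcohol by MnO2; the PMB ether is untouched. The enal is used fresh because 2-substituted acroleins dimerise.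

Step 7
Reactants: 11 hex-1-en-5-yne; 7 tert-butyl (E)-3-{[(tert-butyldimethylsilyl)oxy]methyl}-5-chloropent-3-enoate
Product: 13 tert-butyl (3E,6E)-3-{[(tert-butyldimethylsilyl)oxy]methyl}-7-methylundeca-3,6,10-trienoate, via alkenylalane 12 (not isolated)
Conditions: Me3Al, Cp2ZrCl2 (cat.), (CH2Cl)2, 0 °C to rt; then 7, Pd(PPh3)4 (cat.), THF, rt
Reagents that add atoms: trimethylaluminium, C[Al](C)C
Why: Zirconium-catalysed methylalumination of the alkyne (Negishi carboalumination) is syn, with methyl to the internal carbon, which sets E C4=C5; the terminal alkene reacts far more slowly. The alkenylalane then couples under zerovalent palladium at the primary terminus of the allyl unit of 7 with retention of both olefin geometries; the tert-butyl ester tolerates the alane.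

Step 8
Reactants: 13 tert-butyl (3E,6E)-3-{[(tert-butyldimethylsilyl)oxy]methyl}-7-methylundeca-3,6,10-trienoate; 10 2-{[(4-methoxybenzyl)oxy]methyl}prop-2-enal
Product: 14 tert-butyl (3E,6E,10E)-3-{[(tert-butyldimethylsilyl)oxy]methyl}-11-formyl-12-[(4-methoxybenzyl)oxy]-7-methyldodeca-3,6,10-trienoate
Conditions: second-generation Hoveyda–Grubbs catalyst (5 mol %), 10 (3 equiv), CH2Cl2, 40 °C
Reagents that add atoms: none
Why: Olefin cross-metathesis of a terminal alkene with a 2-substituted acrolein, as with methacrolein; only the monosubstituted olefin of 13 can engage. The thermodynamically preferred isomer has C2 trans to the formyl group, which is the required Cb=C1 geometry.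

Step 9
Reactants: 14 tert-butyl (3E,6E,10E)-3-{[(tert-butyldimethylsilyl)oxy]methyl}-11-formyl-12-[(4-methoxybenzyl)oxy]-7-methyldodeca-3,6,10-trienoate
Product: 15 tert-butyl (3E,6E,10E,12R)-3-{[(tert-butyldimethylsilyl)oxy]methyl}-12-hydroxy-11-{[(4-methoxybenzyl)oxy]methyl}-7-methylpentadeca-3,6,10,14-tetraenoate
Conditions: (+)-Ipc2B(allyl), Et2O, −78 °C; then NaBO3·4H2O, THF/H2O, rt
Reagents that add atoms: (+)-B-allyldiisopinocampheylborane, C=CCB([C@H]1C[C@H]2C[C@@H]([C@@H]1C)C2(C)C)[C@H]1C[C@H]2C[C@@H]([C@@H]1C)C2(C)C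
Why: Brown allylation; the reagent from (−)-alpha-pinene adds through a closed chair array to the Re face of an aldehyde whose substituent outranks allyl, giving (R)-Cc. Addition is 1,2 only, and the ester is inert at −78 °C.

Step 10
Reactants: 15 tert-butyl (3E,6E,10E,12R)-3-{[(tert-butyldimethylsilyl)oxy]methyl}-12-hydroxy-11-{[(4-methoxybenzyl)oxy]methyl}-7-methylpentadeca-3,6,10,14-tetraenoate; 16 2-methylbut-2-ene
Product: 17 tert-butyl (3E,6E,10E,12R)-3-{[(tert-butyldimethylsilyl)oxy]methyl}-12-hydroxy-11-{[(4-methoxybenzyl)oxy]methyl}-7,15-dimethylhexadeca-3,6,10,14-tetraenoate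
Conditions: second-generation Grubbs catalyst (5 mol %), 2-methylbut-2-ene/CH2Cl2, 35 °C
Reagents that add atoms: none
Why: Cross-metathesis with 2-methylbut-2-ene turns the allyl group into the 3-methylbut-2-enyl group; the trisubstituted olefins do not react and no ring-closing partner is within reach.

Step 11
Reactants: 17 tert-butyl (3E,6E,10E,12R)-3-{[(tert-butyldimethylsilyl)oxy]methyl}-12-hydroxy-11-{[(4-methoxybenzyl)oxy]methyl}-7,15-dimethylhexadeca-3,6,10,14-tetraenoate
Product: 19 (3E,6E,10E,12R)-3-{[(tert-butyldimethylsilyl)oxy]methyl}-12-hydroxy-11-{[(4-methoxybenzyl)oxy]methyl}-7,15-dimethylhexadeca-3,6,10,14-tetraenoic acid, via bis(trimethylsilyl) derivative 18 (not isolated)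
Conditions: Me3SiOTf, 2,6-lutidine, CH2Cl2, 0 °C; then K2CO3, MeOH/H2O, 0 °C; pH 5 work-up
Reagents that add atoms: trimethylsilyl trifluoromethanesulfonate, C[Si](C)(C)OS(=O)(=O)C(F)(F)F (silyl groups of 18 only; none remain in 19)
Why: Silyl triflate converts the tert-butyl ester into a silyl ester with loss of 2-methylpropene under buffered, non-protic conditions that the TBS and PMB ethers and the olefins tolerate. The Cc hydroxyl is silylated in passing, and both Me3Si groups are hydrolysed in the mild basic work-up, where the carboxylate cannot conjugate.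

Step 12
Reactants: 19 (3E,6E,10E,12R)-3-{[(tert-butyldimethylsilyl)oxy]methyl}-12-hydroxy-11-{[(4-methoxybenzyl)oxy]methyl}-7,15-dimethylhexadeca-3,6,10,14-tetraenoic acid
Product: 20 (4E,7E,11E,13R)-4-{[(tert-butyldimethylsilyl)oxy]methyl}-12-{[(4-methoxybenzyl)oxy]methyl}-8-methyl-13-(3-methylbut-2-en-1-yl)-1-oxacyclotrideca-4,7,11-trien-2-one
Conditions: 2-methyl-6-nitrobenzoic anhydride, DMAP, CH2Cl2 (1 mM), rt, slow addition
Reagents that add atoms: none
Why: Shiina macrolactonisation: the mixed anhydride acylates the Cc hydroxyl at room temperature under high dilution. The 13-membered ring with two E olefins and one ring-cis olefin is unstrained, and the mild conditions limit migration of the beta,gamma-olefin; Cc is not touched.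

Step 13
Reactants: 20 (4E,7E,11E,13R)-4-{[(tert-butyldimethylsilyl)oxy]methyl}-12-{[(4-methoxybenzyl)oxy]methyl}-8-methyl-13-(3-methylbut-2-en-1-yl)-1-oxacyclotrideca-4,7,11-trien-2-one
Product: 23 (1S,2E,5E,9R)-2-{[(tert-butyldimethylsilyl)oxy]methyl}-9-{(2Z)-1-[(4-methoxybenzyl)oxy]-6-methylhepta-2,5-dien-2-yl}-6-methylcyclonona-2,5-diene-1-carboxylic acid, via silyl ketene acetal 21 (not isolated), via trimethylsilyl ester 22 (not isolated)
Conditions: LiN(iPr)2, Me3SiCl/Et3N (in situ), THF, −78 °C; warm to rt, then 60 °C; aqueous citric acid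
Reagents that add atoms: chlorotrimethylsilane, C[Si](C)(C)Cl (silyl groups of 21 and 22 only; none remain in 23)
Why: LiN(iPr)2 removes a C9 proton of 20 (alpha to the carbonyl and allylic to C7=C8) and Me3SiCl traps the dienolate as the ring-cis O-silyl ketene acetal 21, in which C8 is trans to the silyloxy group. On warming, 21 undergoes a suprafacial [3,3] shift through the six-centre array C9–C10–O–Cc–Cb–C1, forming C1–C9 and breaking Cc–O to give silyl ester 22, which is hydrolysed to 23 on work-up; the closest known reaction type is the ring-contracting Ireland–Claisen rearrangement of macrocyclic allylic lactones to 2-alkenylcycloalkanecarboxylic acids. The nine-membered carbocycle is closed by contraction of the 13-membered ring (C9 bonds across the ring to C1), not by end-to-end cyclisation, so both ring olefins keep the geometry with which they were made. C1 is set by chirality transfer from Cc: with the 3-methylbut-2-enyl group outside (trans to C1 in the new Cb=Cc bond), the (R) carbinol puts C9 on the face of the E Cb=C1 olefin that gives the required C1. C9 is set by the shape of the array: in the boat, C8 and C2 both point away from the six-centre ring and the trans C1/C9 pair of 23 results, whereas the chair would hold C8 axial over the Ca-bearing Cb and give the C9 epimer. The step needs alpha-deprotonation without conjugation of the beta,gamma-olefin (low temperature, in situ silylation), the prenyl-outside rotamer (favoured as in acyclic cases) and the boat (favoured by the tether, and helped by the small Me3Si group, which eclipses Ca in that array).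

Step 14
Reactants: 23 (1S,2E,5E,9R)-2-{[(tert-butyldimethylsilyl)oxy]methyl}-9-{(2Z)-1-[(4-methoxybenzyl)oxy]-6-methylhepta-2,5-dien-2-yl}-6-methylcyclonona-2,5-diene-1-carboxylic acid
Product: 24 [(1S,2E,5E,9R)-2-{[(tert-butyldimethylsilyl)oxy]methyl}-9-{(2Z)-1-[(4-methoxybenzyl)oxy]-6-methylhepta-2,5-dien-2-yl}-6-methylcyclonona-2,5-dien-1-yl]methanol
Conditions: LiAlH4, THF, 0 °C to rt
Reagents that add atoms: none
Why: Hydride reduction of the carboxylic acid to the primary alcohol; the carboxylate cannot enolise, so C9 is safe, and the ethers and isolated olefins are inert.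

Step 15
Reactants: 24 [(1S,2E,5E,9R)-2-{[(tert-butyldimethylsilyl)oxy]methyl}-9-{(2Z)-1-[(4-methoxybenzyl)oxy]-6-methylhepta-2,5-dien-2-yl}-6-methylcyclonona-2,5-dien-1-yl]methanol
Product: 25 tert-butyldimethylsilyl ether of 24 (both ring CH2O groups as TBS ethers; Ca as PMB ether)
Conditions: TBSCl, imidazole, DMF, rt
Reagents that add atoms: tert-butyldimethylsilyl chloride, CC(C)(C)[Si](C)(C)Cl
Why: Silylation of the only free hydroxyl; this masks the hydroxyl homoallylic to C7=C8 before the directed hydrogenation.

Step 16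
Reactants: 25 tert-butyldimethylsilyl ether of 24
Product: 26 (2Z)-2-[(1R,2S,3E,6E)-2,3-bis({[(tert-butyldimethylsilyl)oxy]methyl})-7-methylcyclonona-3,6-dien-1-yl]-6-methylhepta-2,5-dien-1-ol
Conditions: DDQ, CH2Cl2/pH 7 buffer, 0 °C
Reagents that add atoms: none
Why: Oxidative cleavage of the PMB ether by DDQ; buffering and low temperature protect the skipped diene and the silyl ethers.

Step 17
Reactants: 26 (2Z)-2-[(1R,2S,3E,6E)-2,3-bis({[(tert-butyldimethylsilyl)oxy]methyl})-7-methylcyclonona-3,6-dien-1-yl]-6-methylhepta-2,5-dien-1-ol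
Product: 27 (2R)-2-[(1S,2S,3E,6E)-2,3-bis({[(tert-butyldimethylsilyl)oxy]methyl})-7-methylcyclonona-3,6-dien-1-yl]-6-methylhept-5-en-1-ol
Conditions: H2 (100 atm), Ru(OAc)2(BINAP) (cat.) of the enantiomeric series that gives (R)-Cb, MeOH, 25 °C
Reagents that add atoms: none
Why: Hydroxyl-directed asymmetric hydrogenation of an allylic alcohol: only Cb=Cc has a free allylic hydroxyl to bind ruthenium, and the other three trisubstituted olefins are inert to this catalyst. The appropriate enantiomer of the ligand should deliver H2 to the face that makes Cb (R), whatever the geometry at Cc; the catalyst rather than C1 is expected to control the face.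

Step 18
Reactants: 27 (2R)-2-[(1S,2S,3E,6E)-2,3-bis({[(tert-butyldimethylsilyl)oxy]methyl})-7-methylcyclonona-3,6-dien-1-yl]-6-methylhept-5-en-1-ol
Product: 28 (2R)-2-[(1S,2S,3E,6E)-2,3-bis({[(tert-butyldimethylsilyl)oxy]methyl})-7-methylcyclonona-3,6-dien-1-yl]-6-methylhept-5-en-1-yl acetate
Conditions: Ac2O, pyridine, DMAP (cat.), CH2Cl2, 0 °C to rt
Reagents that add atoms: acetic anhydride, CC(=O)OC(C)=O
Why: Acylation of the single free primary hydroxyl.

Step 19
Reactants: 28 (2R)-2-[(1S,2S,3E,6E)-2,3-bis({[(tert-butyldimethylsilyl)oxy]methyl})-7-methylcyclonona-3,6-dien-1-yl]-6-methylhept-5-en-1-yl acetate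
Product: 29 (2R)-2-[(1S,2S,3E,6E)-2,3-bis(hydroxymethyl)-7-methylcyclonona-3,6-dien-1-yl]-6-methylhept-5-en-1-yl acetate
Conditions: HF·pyridine, THF/pyridine, 0 °C to rt
Reagents that add atoms: none
Why: Acidic fluoride removes both primary silyl ethers without cleaving or migrating the acetate.

Step 20
Reactants: 29 (2R)-2-[(1S,2S,3E,6E)-2,3-bis(hydroxymethyl)-7-methylcyclonona-3,6-dien-1-yl]-6-methylhept-5-en-1-yl acetate
Product: 30 (2R)-2-[(1S,2S,3E,6E)-2,3-diformyl-7-methylcyclonona-3,6-dien-1-yl]-6-methylhept-5-en-1-yl acetate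
Conditions: (COCl)2, Me2SO, CH2Cl2, −78 °C; then iPr2NEt, −78 °C to −40 °C; cold pH 7 quench
Reagents that add atoms: none
Why: Double Swern oxidation: both hydroxyls are converted to alkoxysulfonium ions before base is added, so both aldehydes appear together and no hydroxy-aldehyde is left to close to a lactol. The hindered base at low temperature limits epimerisation at C9 and migration of C7=C8; the acetate is inert.

## Compound list

1 | but-2-yne-1,4-diol | OCC#CCO | starting material
2 | 4-[(tert-butyldimethylsilyl)oxy]but-2-yn-1-ol | OCC#CCO[Si](C)(C)C(C)(C)C | intermediate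
3 | (Z)-4-[(tert-butyldimethylsilyl)oxy]-3-iodobut-2-en-1-ol | OC/C=C(\I)CO[Si](C)(C)C(C)(C)C | intermediate
4 | tert-butyl bromoacetate | CC(C)(C)OC(=O)CBr | starting material
5 | bromo(2-tert-butoxy-2-oxoethyl)zinc | CC(C)(C)OC(=O)C[Zn]Br | intermediate (not isolated)
6 | tert-butyl (E)-3-{[(tert-butyldimethylsilyl)oxy]methyl}-5-hydroxypent-3-enoate | OC/C=C(/CO[Si](C)(C)C(C)(C)C)CC(=O)OC(C)(C)C | intermediate
7 | tert-butyl (E)-3-{[(tert-butyldimethylsilyl)oxy]methyl}-5-chloropent-3-enoate | ClC/C=C(/CO[Si](C)(C)C(C)(C)C)CC(=O)OC(C)(C)C | intermediate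
8 | 2-methylidenepropane-1,3-diol | C=C(CO)CO | starting material
9 | 2-{[(4-methoxybenzyl)oxy]methyl}prop-2-en-1-ol | C=C(CO)COCc1ccc(OC)cc1 | intermediate
10 | 2-{[(4-methoxybenzyl)oxy]methyl}prop-2-enal | C=C(C=O)COCc1ccc(OC)cc1 | intermediate
11 | hex-1-en-5-yne | C#CCCC=C | starting material
12 | dimethyl[(1E)-2-methylhexa-1,5-dien-1-yl]alane | C=CCC/C(C)=C/[Al](C)C | intermediate (not isolated)
13 | tert-butyl (3E,6E)-3-{[(tert-butyldimethylsilyl)oxy]methyl}-7-methylundeca-3,6,10-trienoate | C=CCC/C(C)=C/C/C=C(/CO[Si](C)(C)C(C)(C)C)CC(=O)OC(C)(C)C | intermediate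
14 | tert-butyl (3E,6E,10E)-3-{[(tert-butyldimethylsilyl)oxy]methyl}-11-formyl-12-[(4-methoxybenzyl)oxy]-7-methyldodeca-3,6,10-trienoate | O=C/C(COCc1ccc(OC)cc1)=C/CC/C(C)=C/C/C=C(/CO[Si](C)(C)C(C)(C)C)CC(=O)OC(C)(C)C | intermediate
15 | tert-butyl (3E,6E,10E,12R)-3-{[(tert-butyldimethylsilyl)oxy]methyl}-12-hydroxy-11-{[(4-methoxybenzyl)oxy]methyl}-7-methylpentadeca-3,6,10,14-tetraenoate | C=CC[C@@H](O)/C(COCc1ccc(OC)cc1)=C/CC/C(C)=C/C/C=C(/CO[Si](C)(C)C(C)(C)C)CC(=O)OC(C)(C)C | intermediate
16 | 2-methylbut-2-ene | CC=C(C)C | starting material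
17 | tert-butyl (3E,6E,10E,12R)-3-{[(tert-butyldimethylsilyl)oxy]methyl}-12-hydroxy-11-{[(4-methoxybenzyl)oxy]methyl}-7,15-dimethylhexadeca-3,6,10,14-tetraenoate | CC(C)=CC[C@@H](O)/C(COCc1ccc(OC)cc1)=C/CC/C(C)=C/C/C=C(/CO[Si](C)(C)C(C)(C)C)CC(=O)OC(C)(C)C | intermediate
18 | trimethylsilyl ester and 12-O-trimethylsilyl ether of 19 | CC(C)=CC[C@@H](O[Si](C)(C)C)/C(COCc1ccc(OC)cc1)=C/CC/C(C)=C/C/C=C(/CO[Si](C)(C)C(C)(C)C)CC(=O)O[Si](C)(C)C | intermediate (not isolated)
19 | (3E,6E,10E,12R)-3-{[(tert-butyldimethylsilyl)oxy]methyl}-12-hydroxy-11-{[(4-methoxybenzyl)oxy]methyl}-7,15-dimethylhexadeca-3,6,10,14-tetraenoic acid | CC(C)=CC[C@@H](O)/C(COCc1ccc(OC)cc1)=C/CC/C(C)=C/C/C=C(/CO[Si](C)(C)C(C)(C)C)CC(=O)O | intermediate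
20 | (4E,7E,11E,13R)-4-{[(tert-butyldimethylsilyl)oxy]methyl}-12-{[(4-methoxybenzyl)oxy]methyl}-8-methyl-13-(3-methylbut-2-en-1-yl)-1-oxacyclotrideca-4,7,11-trien-2-one | O=C1C/C(CO[Si](C)(C)C(C)(C)C)=C\C/C=C(\C)CC/C=C(\COCc2ccc(OC)cc2)[C@@H](CC=C(C)C)O1 | intermediate
21 | ring-cis O-trimethylsilyl ketene acetal of 20 (C8 trans to OSiMe3) | C[Si](C)(C)O/C1=C/C(CO[Si](C)(C)C(C)(C)C)=C\C/C=C(\C)CC/C=C(\COCc2ccc(OC)cc2)[C@@H](CC=C(C)C)O1 | intermediate (not isolated)
22 | trimethylsilyl ester of 23 | COc1ccc(COC/C(=C\CC=C(C)C)[C@@H]2CC/C(C)=C/C/C=C(/CO[Si](C)(C)C(C)(C)C)[C@H]2C(=O)O[Si](C)(C)C)cc1 | intermediate (not isolated)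
23 | (1S,2E,5E,9R)-2-{[(tert-butyldimethylsilyl)oxy]methyl}-9-{(2Z)-1-[(4-methoxybenzyl)oxy]-6-methylhepta-2,5-dien-2-yl}-6-methylcyclonona-2,5-diene-1-carboxylic acid | COc1ccc(COC/C(=C\CC=C(C)C)[C@@H]2CC/C(C)=C/C/C=C(/CO[Si](C)(C)C(C)(C)C)[C@H]2C(=O)O)cc1 | intermediate
24 | [(1S,2E,5E,9R)-2-{[(tert-butyldimethylsilyl)oxy]methyl}-9-{(2Z)-1-[(4-methoxybenzyl)oxy]-6-methylhepta-2,5-dien-2-yl}-6-methylcyclonona-2,5-dien-1-yl]methanol | COc1ccc(COC/C(=C\CC=C(C)C)[C@@H]2CC/C(C)=C/C/C=C(/CO[Si](C)(C)C(C)(C)C)[C@H]2CO)cc1 | intermediate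
25 | tert-butyldimethylsilyl ether of 24 | COc1ccc(COC/C(=C\CC=C(C)C)[C@@H]2CC/C(C)=C/C/C=C(/CO[Si](C)(C)C(C)(C)C)[C@H]2CO[Si](C)(C)C(C)(C)C)cc1 | intermediate
26 | (2Z)-2-[(1R,2S,3E,6E)-2,3-bis({[(tert-butyldimethylsilyl)oxy]methyl})-7-methylcyclonona-3,6-dien-1-yl]-6-methylhepta-2,5-dien-1-ol | OC/C(=C\CC=C(C)C)[C@@H]1CC/C(C)=C/C/C=C(/CO[Si](C)(C)C(C)(C)C)[C@H]1CO[Si](C)(C)C(C)(C)C | intermediate
27 | (2R)-2-[(1S,2S,3E,6E)-2,3-bis({[(tert-butyldimethylsilyl)oxy]methyl})-7-methylcyclonona-3,6-dien-1-yl]-6-methylhept-5-en-1-ol | OC[C@H](CCC=C(C)C)[C@@H]1CC/C(C)=C/C/C=C(/CO[Si](C)(C)C(C)(C)C)[C@H]1CO[Si](C)(C)C(C)(C)C | intermediate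
28 | (2R)-2-[(1S,2S,3E,6E)-2,3-bis({[(tert-butyldimethylsilyl)oxy]methyl})-7-methylcyclonona-3,6-dien-1-yl]-6-methylhept-5-en-1-yl acetate | CC(=O)OC[C@H](CCC=C(C)C)[C@@H]1CC/C(C)=C/C/C=C(/CO[Si](C)(C)C(C)(C)C)[C@H]1CO[Si](C)(C)C(C)(C)C | intermediate
29 | (2R)-2-[(1S,2S,3E,6E)-2,3-bis(hydroxymethyl)-7-methylcyclonona-3,6-dien-1-yl]-6-methylhept-5-en-1-yl acetate | CC(=O)OC[C@H](CCC=C(C)C)[C@@H]1CC/C(C)=C/C/C=C(/CO)[C@H]1CO | intermediate
30 | (2R)-2-[(1S,2S,3E,6E)-2,3-diformyl-7-methylcyclonona-3,6-dien-1-yl]-6-methylhept-5-en-1-yl acetate | CC(=O)OC[C@H](CCC=C(C)C)[C@@H]1CC/C(C)=C/C/C=C(/C=O)[C@H]1C=O | target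

## Step count and least certain steps

Total: 20 steps. Longest linear sequence: 18 steps (steps 1–4 and 7–20, from but-2-yne-1,4-diol).

**Step 13 (key step).** The most likely failure is loss of control at C9: the chair array may compete with the boat, because the 2-substituent of the allyl unit (Ca) eclipses the silyloxy group in the boat. C1 would still be correct. A slow shift, because strain builds in the E-cyclononene, could also let the ketene acetal decompose. Fallback, from 20 back to 24, by thermodynamic rather than kinetic control of C9: the rearrangement is run as before and the acid that contains the C9 epimer F1 is methylated (Me3SiCHN2, MeOH/toluene) to the methyl ester F2. Brief treatment with NaOMe in MeOH at 0 °C equilibrates C9 through the dienolate, with kinetic alpha-protonation, to the trans methyl ester F3, in which the ester lies anti to the branched C1 substituent. LiAlH4 reduction of F3 gives 24.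

**Step 17.** Poor facial selectivity through a mismatch with C1, or slow uptake by this hindered 2-substituted olefin, are the likely failures. Fallback, from 26 back to 27, using carboxyl-directed instead of hydroxyl-directed hydrogenation: 26 is oxidised with MnO2 to the (Z)-enal F4 and with NaClO2/NaH2PO4/2-methylbut-2-ene to the 2-substituted acrylic acid F5. Acids of this type are the best-behaved substrates for Ru(OAc)2(BINAP) and H2; the ligand antipode is chosen in a test reaction. The saturated acid F6 is reduced with LiAlH4 to 27.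

**Step 8.** The cross-metathesis may stall with the hindered, electron-poor 2-substituted acrolein, or the enal may dimerise. Fallback, from 7 back to 14, building the enal by olefination: pent-4-yn-1-ol is carried through the conditions of step 7 with 7 to give the alcohol F7, which is oxidised (Dess–Martin periodinane) to the aldehyde F8. A tandem oxa-Michael/Horner–Wadsworth–Emmons reaction with trimethyl 2-phosphonoacrylate and sodium 4-methoxybenzyl oxide gives the (E)-enoate F9. DIBAL-H at −78 °C reduces the methyl enoate in the presence of the tert-butyl ester to the allylic alcohol F10, and MnO2 gives 14.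

**Step 12.** Activation of a beta,gamma-unsaturated acid can lead, through a ketene, to migration of C7=C8 or to oligomers, and the Cc hydroxyl is hindered. Fallback, from 14 back to 20, activating the alcohol instead of the acid: allylation of 14 with (−)-Ipc2B(allyl) gives the (12S) carbinol F11, cross-metathesis with 16 gives F12, and silyl-triflate cleavage of the ester gives the (12S) seco acid F13. Mitsunobu lactonisation (PPh3, diisopropyl azodicarboxylate, toluene, high dilution) closes the ring with inversion at Cc to 20. SN2' attack at C1 is the risk of this variant.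

**Step 20.** Amine-induced epimerisation at C9, migration of C7=C8, or partial oxidation followed by lactol and lactone formation could occur. Fallback, from 24 back to 30, unmasking the two aldehydes one after the other so that no 1,4-hydroxy-aldehyde ever exists: 24 is oxidised (Dess–Martin periodinane, NaHCO3) to the aldehyde F14 and protected (MeOSiMe3, Me3SiOTf cat., −78 °C) as the dimethyl acetal F15. The PMB group is removed with DDQ to give F16, which is hydrogenated as in step 17 to F17 and acetylated to F18. HF·pyridine frees the allylic alcohol F19, MnO2 gives the enal F20, and aqueous oxalic acid in THF releases 30.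

## Further compounds

F1 | step 13 | (1R,2E,5E,9R)-2-{[(tert-butyldimethylsilyl)oxy]methyl}-9-{(2Z)-1-[(4-methoxybenzyl)oxy]-6-methylhepta-2,5-dien-2-yl}-6-methylcyclonona-2,5-diene-1-carboxylic acid (C9 epimer of 23) | COc1ccc(COC/C(=C\CC=C(C)C)[C@@H]2CC/C(C)=C/C/C=C(/CO[Si](C)(C)C(C)(C)C)[C@@H]2C(=O)O)cc1
F2 | step 13 | methyl ester of F1 | COc1ccc(COC/C(=C\CC=C(C)C)[C@@H]2CC/C(C)=C/C/C=C(/CO[Si](C)(C)C(C)(C)C)[C@@H]2C(=O)OC)cc1
F3 | step 13 | methyl ester of 23 | COc1ccc(COC/C(=C\CC=C(C)C)[C@@H]2CC/C(C)=C/C/C=C(/CO[Si](C)(C)C(C)(C)C)[C@H]2C(=O)OC)cc1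
F4 | step 17 | (2Z)-2-[(1R,2S,3E,6E)-2,3-bis({[(tert-butyldimethylsilyl)oxy]methyl})-7-methylcyclonona-3,6-dien-1-yl]-6-methylhepta-2,5-dienal | O=C/C(=C\CC=C(C)C)[C@@H]1CC/C(C)=C/C/C=C(/CO[Si](C)(C)C(C)(C)C)[C@H]1CO[Si](C)(C)C(C)(C)C
F5 | step 17 | (2Z)-2-[(1R,2S,3E,6E)-2,3-bis({[(tert-butyldimethylsilyl)oxy]methyl})-7-methylcyclonona-3,6-dien-1-yl]-6-methylhepta-2,5-dienoic acid | OC(=O)/C(=C\CC=C(C)C)[C@@H]1CC/C(C)=C/C/C=C(/CO[Si](C)(C)C(C)(C)C)[C@H]1CO[Si](C)(C)C(C)(C)C
F6 | step 17 | (2R)-2-[(1R,2S,3E,6E)-2,3-bis({[(tert-butyldimethylsilyl)oxy]methyl})-7-methylcyclonona-3,6-dien-1-yl]-6-methylhept-5-enoic acid | OC(=O)[C@H](CCC=C(C)C)[C@@H]1CC/C(C)=C/C/C=C(/CO[Si](C)(C)C(C)(C)C)[C@H]1CO[Si](C)(C)C(C)(C)C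
F7 | step 8 | tert-butyl (3E,6E)-3-{[(tert-butyldimethylsilyl)oxy]methyl}-10-hydroxy-7-methyldeca-3,6-dienoate | OCCC/C(C)=C/C/C=C(/CO[Si](C)(C)C(C)(C)C)CC(=O)OC(C)(C)C
F8 | step 8 | tert-butyl (3E,6E)-3-{[(tert-butyldimethylsilyl)oxy]methyl}-7-methyl-10-oxodeca-3,6-dienoate | O=CCC/C(C)=C/C/C=C(/CO[Si](C)(C)C(C)(C)C)CC(=O)OC(C)(C)C
F9 | step 8 | tert-butyl (3E,6E,10E)-3-{[(tert-butyldimethylsilyl)oxy]methyl}-11-(methoxycarbonyl)-12-[(4-methoxybenzyl)oxy]-7-methyldodeca-3,6,10-trienoate | COC(=O)/C(COCc1ccc(OC)cc1)=C/CC/C(C)=C/C/C=C(/CO[Si](C)(C)C(C)(C)C)CC(=O)OC(C)(C)C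
F10 | step 8 | tert-butyl (3E,6E,10Z)-3-{[(tert-butyldimethylsilyl)oxy]methyl}-11-(hydroxymethyl)-12-[(4-methoxybenzyl)oxy]-7-methyldodeca-3,6,10-trienoate | OC/C(COCc1ccc(OC)cc1)=C/CC/C(C)=C/C/C=C(/CO[Si](C)(C)C(C)(C)C)CC(=O)OC(C)(C)C
F11 | step 12 | (12S) epimer of 15 | C=CC[C@H](O)/C(COCc1ccc(OC)cc1)=C/CC/C(C)=C/C/C=C(/CO[Si](C)(C)C(C)(C)C)CC(=O)OC(C)(C)C
F12 | step 12 | (12S) epimer of 17 | CC(C)=CC[C@H](O)/C(COCc1ccc(OC)cc1)=C/CC/C(C)=C/C/C=C(/CO[Si](C)(C)C(C)(C)C)CC(=O)OC(C)(C)C
F13 | step 12 | (12S) epimer of 19 | CC(C)=CC[C@H](O)/C(COCc1ccc(OC)cc1)=C/CC/C(C)=C/C/C=C(/CO[Si](C)(C)C(C)(C)C)CC(=O)O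
F14 | step 20 | (1S,2E,5E,9R)-2-{[(tert-butyldimethylsilyl)oxy]methyl}-9-{(2Z)-1-[(4-methoxybenzyl)oxy]-6-methylhepta-2,5-dien-2-yl}-6-methylcyclonona-2,5-diene-1-carbaldehyde | COc1ccc(COC/C(=C\CC=C(C)C)[C@@H]2CC/C(C)=C/C/C=C(/CO[Si](C)(C)C(C)(C)C)[C@H]2C=O)cc1
F15 | step 20 | dimethyl acetal of F14 | COc1ccc(COC/C(=C\CC=C(C)C)[C@@H]2CC/C(C)=C/C/C=C(/CO[Si](C)(C)C(C)(C)C)[C@H]2C(OC)OC)cc1
F16 | step 20 | allylic alcohol from F15 (PMB replaced by H) | OC/C(=C\CC=C(C)C)[C@@H]1CC/C(C)=C/C/C=C(/CO[Si](C)(C)C(C)(C)C)[C@H]1C(OC)OC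
F17 | step 20 | (R)-Cb saturated alcohol from F16 | OC[C@H](CCC=C(C)C)[C@@H]1CC/C(C)=C/C/C=C(/CO[Si](C)(C)C(C)(C)C)[C@H]1C(OC)OC
F18 | step 20 | acetate of F17 | CC(=O)OC[C@H](CCC=C(C)C)[C@@H]1CC/C(C)=C/C/C=C(/CO[Si](C)(C)C(C)(C)C)[C@H]1C(OC)OC
F19 | step 20 | desilylated allylic alcohol from F18 | CC(=O)OC[C@H](CCC=C(C)C)[C@@H]1CC/C(C)=C/C/C=C(/CO)[C@H]1C(OC)OC
F20 | step 20 | C9 dimethyl acetal of 30 | CC(=O)OC[C@H](CCC=C(C)C)[C@@H]1CC/C(C)=C/C/C=C(/C=O)[C@H]1C(OC)OC
A1 | alternative 1 | (E)-7-(trimethylsilyl)hept-2-en-6-ynal | C[Si](C)(C)C#CCC/C=C/C=O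
A2 | alternative 1 | (Z)-1-ethoxy-6-methylhepta-1,5-diene | CCO/C=C\CCC=C(C)C
A3 | alternative 1 | all-cis 2-ethoxy-3-(4-methylpent-3-en-1-yl)-4-[4-(trimethylsilyl)but-3-yn-1-yl]-3,4-dihydro-2H-pyran | CCO[C@H]1OC=C[C@@H](CCC#C[Si](C)(C)C)[C@H]1CCC=C(C)C
A4 | alternative 2 | cis-fused 7a-hydroxy-3a-methyloctahydro-1H-inden-4-yl 4-methylbenzenesulfonate carrying the silyl-protected side chain at C1 | CC(C)(C)[Si](C)(C)OC[C@H](CCC=C(C)C)[C@@H]1CC[C@]2(C)[C@@H](OS(=O)(=O)c3ccc(C)cc3)CCC[C@]12O
A5 | alternative 2 | (E)-cyclononenone with C1 and Cb in place | CC(C)(C)[Si](C)(C)OC[C@H](CCC=C(C)C)[C@@H]1CC/C(C)=C/CCCC1=O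
A6 | alternative 3 | trans-1-alkenyl-5-(prop-1-en-2-yl)-2-{[(tert-butyldimethylsilyl)oxy]methyl}cyclopent-2-en-1-ol (alkenyl = 3-{[(4-methoxybenzyl)oxy]methyl}-7-methylocta-1,6-dien-2-yl) | C=C(C)[C@H]1CC=C(CO[Si](C)(C)C(C)(C)C)[C@]1(O)C(=C)[C@@H](CCC=C(C)C)COCc1ccc(OC)cc1
A7 | alternative 3 | nine-membered dienone with the C9 ketone | COc1ccc(COC[C@H](CCC=C(C)C)[C@@H]2CC/C(C)=C/C/C=C(/CO[Si](C)(C)C(C)(C)C)C2=O)cc1
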